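The strategy rests on a masked twofold axis. Both arenes are 3,4,5-trimethoxyphenyl, and once the O1–C2 bond of the oxolane ring is cut, C3 and C4 (both R) each carry one ArCH2 arm and one CH2O arm. The target is therefore a (2R,3R)-2,3-dibenzylbutane-1,4-diol in which one oxygen is bonded to the benzylic carbon of the opposite half.
Last disconnection, O1–C2: a hydroxyl-directed remote benzylic C–H etherification (alkoxy radical, 1,5-hydrogen transfer) on the mono-ester of that diol. It closes the only non-aromatic ring, late in the route, and sets C2.
Central disconnection, C3–C4: oxidative homocoupling of two identical chiral imide enolates made from 3-(3,4,5-trimethoxyphenyl)propanoic acid and (S)-4-isopropyl-2-oxazolidinone. It sets C3 and C4 together and closes no ring.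
Between the two: removal of both auxiliaries, reduction to the C2-symmetric diol, and acylation of one of two homotopic hydroxyls, for which only one mono-ester is possible.
Key step: step 2

Remark: the ring is numbered O1, C2 (aryl), C3 (CH2OH), C4 (benzyl), C5. Read this way the target SMILES is (2S,3R,4R), with the C3 and C4 arms cis to each other and the C2 aryl group trans to both. Ar = 3,4,5-trimethoxyphenyl.

Step 1
Reactants: 1 3-(3,4,5-trimethoxyphenyl)propanoic acid; 2 (S)-4-isopropyl-2-oxazolidinone
Product: 4 (S)-4-isopropyl-3-[3-(3,4,5-trimethoxyphenyl)propanoyl]-2-oxazolidinone, via mixed pivalic anhydride 3 (not isolated)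
Conditions: PivCl, Et3N, THF, −20 °C; then LiCl and 2, −20 °C → rt
Reagents that add atoms: pivaloyl chloride CC(C)(C)C(=O)Cl (its acyl group is held only in 3 and leaves again as pivalate)
Why: N-acylation of an oxazolidinone through a mixed anhydride, in which the hindered pivaloyl carbonyl of 3 is spared, so the LiCl-activated, Et3N-deprotonated auxiliary attacks only the arylpropanoyl carbonyl, and no strong base and no stereocentre-forming event is involved.

Step 2
Reactants: 4 (S)-4-isopropyl-3-[3-(3,4,5-trimethoxyphenyl)propanoyl]-2-oxazolidinone (two molecules)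
Product: 7 (4S,4'S)-3,3'-[(2R,3R)-2,3-bis(3,4,5-trimethoxybenzyl)butanedioyl]bis(4-isopropyl-2-oxazolidinone), via lithium Z-enolate 5 (not isolated), via trichlorotitanium Z-enolate 6 (not isolated)
Conditions: lithium diisopropylamide (1.1 equiv), THF, −78 °C; TiCl4 (1.1 equiv), −78 → 0 °C; aq NH4Cl; chromatography, then crystallization
Reagents that add atoms: lithium diisopropylamide CC(C)[N-]C(C)C.[Li+] (lithium held only in 5); titanium tetrachloride Cl[Ti](Cl)(Cl)Cl (the TiCl3 unit is held only in 6)
Why: Deprotonation gives the chelated Z-enolate 5, exchange with TiCl4 gives the tetravalent titanium enolate 6, and inner-sphere electron transfer releases trivalent titanium and an α-carbonyl radical (or its metal-bound equivalent) that bonds to the α-carbon of a second enolate unit, so the C3–C4 bond and the full carbon skeleton arise in one operation. The closest known reaction type is the oxidative dimerization of lithium or titanium enolates of chiral N-(3-arylpropanoyl)oxazolidinones to like-configured 2,3-dibenzylsuccinic derivatives. No ring is closed in this step. Both new stereocentres are set by the auxiliary: in each chelated Z-enolate the isopropyl group shields one face, bonding occurs on the open face as in the standard alkylation of such enolates, and with the ranking C(=O)N > new CH > CH2Ar this face corresponds to R at each carbon. The step needs like (R,R) rather than unlike (R,S) coupling, which the two identical (S)-auxiliaries should secure by acting in the same sense, while no cross-selectivity is required because the partners are identical, the imide has a single enolizable position, and the trimethoxyarene should tolerate TiCl4 at low temperature. Because both auxiliaries are still attached, the (R,S) and (S,S) isomers are diastereomers of 7 and can be removed here, which fixes the stereochemical purity of the backbone.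

Step 3
Reactants: 7 (4S,4'S)-3,3'-[(2R,3R)-2,3-bis(3,4,5-trimethoxybenzyl)butanedioyl]bis(4-isopropyl-2-oxazolidinone)
Product: 9 (2R,3R)-2,3-bis(3,4,5-trimethoxybenzyl)butanedioic acid, via bis(peroxy acid) 8 (not isolated)
Conditions: LiOH, 30% aq H2O2, THF/H2O, 0 °C → rt; aq Na2SO3; CH2Cl2 extraction to recover 2; 1 M HCl to pH 2, EtOAc
Reagents that add atoms: hydrogen peroxide OO (delivered as LiOOH)
Why: Hydroperoxide-mediated imide cleavage, in which the small, strongly nucleophilic but weakly basic HOO− attacks the exocyclic carbonyl even of hindered α-branched imides, so both auxiliaries should leave intact without opening of the oxazolidinone ring or epimerization of the two backbone centres, and the peracid groups of 8 are reduced by sulfite in the quench.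

Step 4
Reactants: 9 (2R,3R)-2,3-bis(3,4,5-trimethoxybenzyl)butanedioic acid
Product: 10 (2R,3R)-2,3-bis(3,4,5-trimethoxybenzyl)butane-1,4-diol
Conditions: LiAlH4 (excess), THF, 0 °C → reflux; H2O, 15% aq NaOH, H2O; filter
Reagents that add atoms: none
Why: Hydride reduction of carboxylic acids with LiAlH4, in which the dicarboxylate formed first cannot enolize, so both acid groups go to CH2OH with the two stereocentres untouched (the descriptors stay R,R because CH2OH keeps the rank of CO2H) and the aryl methyl ethers are inert.

Step 5
Reactants: 10 (2R,3R)-2,3-bis(3,4,5-trimethoxybenzyl)butane-1,4-diol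
Product: 11 (2R,3R)-4-hydroxy-2,3-bis(3,4,5-trimethoxybenzyl)butyl pivalate
Conditions: PivCl (0.9 equiv, slow addition), pyridine, CH2Cl2, −20 → 0 °C
Reagents that add atoms: pivaloyl chloride CC(C)(C)C(=O)Cl
Why: Statistical mono-esterification with a limiting amount of a bulky acyl chloride, in which the twofold axis makes the hydroxyls homotopic so that only one mono-ester can form (acyl migration would be degenerate), unreacted diol and doubly acylated material are separated and returned to 10, and an acyloxy group is chosen because it makes its own OCH2 hydrogens poor partners for the electrophilic alkoxy radical of step 6.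

Step 6
Reactants: 11 (2R,3R)-4-hydroxy-2,3-bis(3,4,5-trimethoxybenzyl)butyl pivalate
Product: 13 [(2S,3R,4R)-4-(3,4,5-trimethoxybenzyl)-2-(3,4,5-trimethoxyphenyl)oxolan-3-yl]methyl pivalate, via alkoxylead triacetate 12 (not isolated)
Conditions: Pb(OAc)4 (1.2 equiv, freed of AcOH), dried CaCO3, benzene, reflux, Ar; filter; aq NaHCO3
Reagents that add atoms: lead tetraacetate CC(=O)O[Pb](OC(C)=O)(OC(C)=O)OC(C)=O (lead and acetate are held only in 12)
Why: Lead tetraacetate cyclization of an alcohol onto a δ C–H bond (alkoxy-radical 1,5-hydrogen atom transfer, the oxidative relative of the hypoiodite and Barton reactions), in which ligand exchange gives 12, homolysis of its O–Pb bond gives the alkoxy radical, this radical takes through a six-membered transition state the weak, electron-rich benzylic hydrogen on the δ carbon of the opposite half rather than the stronger, ester-deactivated δ OCH2 hydrogen, the trivalent lead species oxidizes the benzylic radical to the cation, and the regenerated hydroxyl closes the five-membered ring on the face that puts the aryl group trans to the C3 CH2OPiv arm and the C4 benzyl arm, which sets C2 as S and is also the more stable arrangement, while CaCO3 takes up the acetic acid that could re-ionize the product.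

Step 7
Reactants: 13 [(2S,3R,4R)-4-(3,4,5-trimethoxybenzyl)-2-(3,4,5-trimethoxyphenyl)oxolan-3-yl]methyl pivalate
Product: 14 [(2S,3R,4R)-4-(3,4,5-trimethoxybenzyl)-2-(3,4,5-trimethoxyphenyl)oxolan-3-yl]methanol (CNP0321241.1)
Conditions: diisobutylaluminium hydride (3 equiv), CH2Cl2, −78 °C; aq potassium sodium tartrate
Reagents that add atoms: none
Why: Reductive ester cleavage, chosen because the pivalate is too hindered for mild carbonate methanolysis but is reduced readily by diisobutylaluminium hydride at low temperature, under conditions that neither ionize nor epimerize the benzylic ether at C2 and leave the aryl ethers and the ring alone, so all three stereocentres are carried into 14.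

Compound list
1 | 3-(3,4,5-trimethoxyphenyl)propanoic acid | COc1cc(CCC(=O)O)cc(OC)c1OC | starting material
2 | (S)-4-isopropyl-2-oxazolidinone | CC(C)[C@H]1COC(=O)N1 | starting material
3 | 3-(3,4,5-trimethoxyphenyl)propanoic pivalic anhydride | COc1cc(CCC(=O)OC(=O)C(C)(C)C)cc(OC)c1OC | intermediate
4 | (S)-4-isopropyl-3-[3-(3,4,5-trimethoxyphenyl)propanoyl]-2-oxazolidinone | COc1cc(CCC(=O)N2[C@@H](C(C)C)COC2=O)cc(OC)c1OC | intermediate
5 | lithium Z-enolate of 4 | COc1cc(C/C=C(\O[Li])N2[C@@H](C(C)C)COC2=O)cc(OC)c1OC | intermediate
6 | trichlorotitanium Z-enolate of 4 | COc1cc(C/C=C(\O[Ti](Cl)(Cl)Cl)N2[C@@H](C(C)C)COC2=O)cc(OC)c1OC | intermediate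
7 | (4S,4'S)-3,3'-[(2R,3R)-2,3-bis(3,4,5-trimethoxybenzyl)butanedioyl]bis(4-isopropyl-2-oxazolidinone) | O=C(N1[C@@H](C(C)C)COC1=O)[C@H](Cc1cc(OC)c(OC)c(OC)c1)[C@@H](Cc1cc(OC)c(OC)c(OC)c1)C(=O)N1[C@@H](C(C)C)COC1=O | intermediate
8 | (2R,3R)-2,3-bis(3,4,5-trimethoxybenzyl)butanediperoxoic acid (present as its dilithium salt) | OOC(=O)[C@H](Cc1cc(OC)c(OC)c(OC)c1)[C@@H](Cc1cc(OC)c(OC)c(OC)c1)C(=O)OO | intermediate
9 | (2R,3R)-2,3-bis(3,4,5-trimethoxybenzyl)butanedioic acid | OC(=O)[C@H](Cc1cc(OC)c(OC)c(OC)c1)[C@@H](Cc1cc(OC)c(OC)c(OC)c1)C(=O)O | intermediate
10 | (2R,3R)-2,3-bis(3,4,5-trimethoxybenzyl)butane-1,4-diol | OC[C@H](Cc1cc(OC)c(OC)c(OC)c1)[C@@H](Cc1cc(OC)c(OC)c(OC)c1)CO | intermediate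
11 | (2R,3R)-4-hydroxy-2,3-bis(3,4,5-trimethoxybenzyl)butyl pivalate | CC(C)(C)C(=O)OC[C@H](Cc1cc(OC)c(OC)c(OC)c1)[C@@H](Cc1cc(OC)c(OC)c(OC)c1)CO | intermediate
12 | alkoxylead triacetate of 11 | CC(C)(C)C(=O)OC[C@H](Cc1cc(OC)c(OC)c(OC)c1)[C@@H](Cc1cc(OC)c(OC)c(OC)c1)CO[Pb](OC(C)=O)(OC(C)=O)OC(C)=O | intermediate
13 | [(2S,3R,4R)-4-(3,4,5-trimethoxybenzyl)-2-(3,4,5-trimethoxyphenyl)oxolan-3-yl]methyl pivalate | COc1cc(C[C@H]2CO[C@H](c3cc(OC)c(OC)c(OC)c3)[C@H]2COC(=O)C(C)(C)C)cc(OC)c1OC | intermediate
14 | [(2S,3R,4R)-4-(3,4,5-trimethoxybenzyl)-2-(3,4,5-trimethoxyphenyl)oxolan-3-yl]methanol (CNP0321241.1) | COc1cc(C[C@H]2CO[C@H](c3cc(OC)c(OC)c(OC)c3)[C@H]2CO)cc(OC)c1OC | target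

Total step count: 7
Longest linear sequence: 7 steps (1 → 4 → 7 → 9 → 10 → 11 → 13 → 14)

Three steps most likely to fail

1. Step 6, ring closure.
- What may go wrong: tetravalent lead may oxidize the electron-rich arenes or the second benzylic position directly. The alkoxy radical may lose formaldehyde by β-scission, add to the nearer arene, or simply be oxidized at the carbinol carbon. Insufficient buffering may re-ionize the new benzylic ether, followed by epimerization at C2 or Friedel-Crafts closure onto the other ring.
- Fallback: it sets out from 10 and comes back at 14, replacing oxygen-directed hydrogen atom transfer by arene-directed hydride abstraction and dropping the protecting group. The free diol 10 is treated with slightly less than one equivalent of DDQ in CH2Cl2 over solid NaHCO3 at 0 °C.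
- Because of the twofold axis, hydride loss from either benzylic CH2 gives the same cation. The hydroxyl of the opposite half should capture it in a five-membered closure, with the aryl group trans to both arms.
- A second closure to the bicyclic bis-ether is held back by the limiting oxidant, and unreacted 10 is recycled.

2. Step 2, homocoupling.
- What may go wrong: poor like/unlike selectivity, incomplete oxidation with return of protonated imide on quench, or α-chlorination of the enolate.
- Fallback: it sets out from 4 and comes back at 10, building the C3–C4 region by two polar alkylations instead of one oxidative dimerization.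
- The sodium enolate of 4 (sodium bis(trimethylsilyl)amide, THF, −78 °C) is alkylated with tert-butyl bromoacetate on the face away from the isopropyl group to give the succinate imide F1.
- LiBH4 (Et2O, one equivalent of water, 0 °C) reduces the imide carbonyl selectively and releases the auxiliary to give the hydroxy ester F2.
- CF3CO2H in CH2Cl2 removes the tert-butyl group and closes the (R)-β-benzyl-γ-butyrolactone F3.
- The lithium enolate of F3 (lithium bis(trimethylsilyl)amide, THF, −78 °C) is alkylated with 3,4,5-trimethoxybenzyl bromide anti to the resident benzyl group to give the trans-(3R,4R)-dibenzylbutyrolactone F4.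
- LiAlH4 in THF opens F4 to 10.

3. Step 3, removal of the auxiliaries.
- What may go wrong: slow cleavage of the second, more crowded imide, competing attack at the ring carbonyl with loss of the auxiliary, or partial epimerization on prolonged exposure to base.
- Fallback: it sets out from 7 and comes back at 10, using reductive instead of hydrolytic cleavage and bypassing 9. LiBH4 with one equivalent of methanol per equivalent of LiBH4 in THF/Et2O at 0 °C should take both exocyclic carbonyls directly to CH2OH under non-basic conditions, and the auxiliary is recovered by chromatography.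

Further compounds
F0 | step 6 | none | none
F1 | step 2 | tert-butyl (R)-4-[(S)-4-isopropyl-2-oxooxazolidin-3-yl]-4-oxo-3-(3,4,5-trimethoxybenzyl)butanoate | O=C(N1[C@@H](C(C)C)COC1=O)[C@H](Cc1cc(OC)c(OC)c(OC)c1)CC(=O)OC(C)(C)C
F2 | step 2 | tert-butyl (R)-3-(hydroxymethyl)-4-(3,4,5-trimethoxyphenyl)butanoate | OC[C@H](Cc1cc(OC)c(OC)c(OC)c1)CC(=O)OC(C)(C)C
F3 | step 2 | (R)-4-(3,4,5-trimethoxybenzyl)dihydrofuran-2(3H)-one | O1C[C@H](Cc2cc(OC)c(OC)c(OC)c2)CC1=O
F4 | step 2 | (3R,4R)-3,4-bis(3,4,5-trimethoxybenzyl)dihydrofuran-2(3H)-one | O1C[C@H](Cc2cc(OC)c(OC)c(OC)c2)[C@@H](Cc2cc(OC)c(OC)c(OC)c2)C1=O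
F0 | step 3 | none | none
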